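## Structural features

The target 16 consists of two phloroglucinol-type benzene rings joined only through one methylene carbon; there is no ring fusion and no stereocentre, so no neighbouring stereocentres have to be related. Ring A is pentasubstituted (C1 OMe, C2 H, C3 OH, C4 CH2 bridge, C5 OH, C6 acetyl) and ring B is hexasubstituted (C1' bridge, C2' OH, C3' methyl, C4' OH, C5' acetyl, C6' OMe). The fragile parts are the four free phenols (oxidation in basic, aerobic media), the two enolizable aryl methyl ketones, the methyl ethers ortho to carbonyl groups (cleaved by strong Lewis acids) and above all the diarylmethane link between two electron-rich rings, which acid or hot base can break or scramble through quinone-methide-like fragments. The real difficulty is regiochemical: eleven ring substituents must be placed, each ring needs one OMe and two OH in a fixed order relative to bridge and acetyl, and the two rings are too alike for an unselective union or late functionalization. The key step exploits that ring A atoms C6, C1, C2 and C3 together with the acetyl group correspond atom for atom to C5, C4, C3, C2 and the C6–CH3 unit of 4-methoxy-6-methyl-2-pyrone (10). The remaining ring A atoms C4 and C5 and the bridge CH2 are the α-carbon, the carbonyl carbon and the β-carbon of a dihydrocoumarin (9) fused to ring B, whose ring oxygen is the C2' hydroxyl of the target. Ring A can therefore be closed by two C–C bonds (C3–C4 and C5–C6) with bridge and ring B already attached.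

## Logic of the disconnections

16 to 14: the bond between C5' of ring B and its acetyl carbon is cut. A methyl ketone on ring B would be deprotonated before the lactone in the enolate chemistry that builds ring A, so it has to come last. The gain is a ring B fragment with one substituent and one base-sensitive group fewer. The forward step must acylate once, at the only CH of ring B, without attacking ring A (whose three oxygens are all conjugated with its own acetyl) and without cutting the bridge.

14 to 13: the O–benzyl bond on the C4' oxygen is cut. This oxygen must be masked while strong base is present; as a free phenoxide it would put a second charge on the lactone and weaken it as an acyl donor. The forward step must remove the benzyl group without reducing the aryl ketone.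

13 to 9 + 10: the ring A bonds C3–C4 and C5–C6 are cut. The C5 oxygen of ring A is traced back to the lactone carbonyl of 9 and the C2' oxygen of ring B to its ring oxygen. All of ring A with its OMe, H, OH and acetyl in the correct order then comes from 10, and the bridge and ring B come from 9. The forward step demands that the enolate of 9 adds to the carbonyl of 10 rather than removing a proton from its methyl group, and that the opened chain then closes on the aryl ester.

9 to 8: the benzyl ether bond is cut, leaving a single phenol to be alkylated; the forward step must keep the aryl lactone closed.

8 to 5 + 6: the aryl–CH2 bond and the lactone C–O bond are cut. Because 5 is mirror-symmetric, its two free ring positions are equivalent and either gives the same lactone. The forward step has to stop after one annulation.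

5 to 4 to 2 to 1: the aryl–CH3 bond between the two oxygens is cut, and the two hydroxyls are converted into acetal directing groups. The forward sequence needs lithiation between the two acetal oxygens rather than next to the OMe group, and an acetal cleavage that does not return the released one-carbon unit to the electron-rich ring.

## Other disconnections considered

Alternative 1: The cut goes through ring B at C4'–C3' and C2'–C1'. This leaves a cyclobutenone that already carries ring A and the bridge, 3-methoxy-2-{[4-methoxy-2,6-bis(methoxymethoxy)phenyl]methyl}cyclobut-2-en-1-one A1, and the siloxyalkyne triisopropyl(prop-1-yn-1-yloxy)silane A2. Heating A1 with A2 should open the four-membered ring to a vinylketene, which adds to the alkyne in a regioselective [2+2] step; 4π opening, 6π closure and tautomerization would then give 4-{[4-methoxy-2,6-bis(methoxymethoxy)phenyl]methyl}-5-methoxy-2-methyl-3-[(triisopropylsilyl)oxy]phenol A3 (Danheiser benzannulation).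
- In favour: the cascade is an established reaction type and needs no base. The positions of methyl, bridge, OMe and both oxygens of ring B follow from the connectivity of A1 and A2. The free C4' hydroxyl of A3 sits ortho to the open C5' position and could direct the later acylation.
- Against it here: A3 carries no acetyl on either ring, so two C-acylations remain. One falls on a ring A that, once its acetals are removed, has two equivalent CH positions and invites double acylation. The differentiation of the ring B oxygens is not needed by the target, and A1 needs several steps from a 2-substituted cyclobutane-1,3-dione.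
- Comparison: on mechanistic precedent alternative 1 is the better plan, since the chosen key step has no direct precedent. On structure the chosen plan is ahead, because 13 already holds the ring A acetyl and leaves one acylation at a single CH. On stereochemistry the two are equal, as nothing has to be controlled. On step economy the chosen route (eight steps) should be clearly shorter.

Alternative 2: The cut goes through ring B at C3'–C2' and C5'–C4'. The same pyrone-refolding idea is applied to the other ring: the lithium enolate of methyl propanoate A5 would add to the lactone carbonyl of 4-methoxy-3-{[4-methoxy-2,6-bis(methoxymethoxy)phenyl]methyl}-6-methyl-2H-pyran-2-one A4. The pyrone would open, and its former C5 would close onto the ester carbonyl to give 1-[2,4-dihydroxy-6-methoxy-3-methyl-5-{[4-methoxy-2,6-bis(methoxymethoxy)phenyl]methyl}phenyl]ethanone A6.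
- In favour: ring B would arrive hexasubstituted with its acetyl in place, so the remaining acylation could only occur on ring A. On the ring selectivity of the late acylation this alternative is better than the chosen plan, although ring A would then offer two equivalent CH positions where 14 offers one.
- Against it here: the annulation is as unprecedented as the chosen one and is less well set up. The pyrone carbonyl of A4 is flanked by the bulky benzylic group, which should slow addition and favour deprotonation of the 6-methyl group. The closing acylation uses a methyl ester, a poorer acyl donor than the aryl lactone of 9, and the enolate of A5 can condense with itself. A4 must be made by C-benzylation and regioselective O-methylation of a hydroxypyrone, whereas 10 is used as bought.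
- Comparison: structurally the two plans are mirror images of one idea and equal in kind of risk. Mechanistically the chosen plan is better, because its second acylation is intramolecular on an activated ester and sets the C2' hydroxyl free. In step economy the alternative should be equal at best, since acetal removal and ring A acylation follow A6.

Alternative 3: The cut goes through ring A at C1–C6 and C5–C4. The finished, benzyl-protected ring B is carried on a cyclobutenone, 2-{[5-acetyl-2,4-bis(benzyloxy)-6-methoxy-3-methylphenyl]methyl}-3-(benzyloxy)cyclobut-2-en-1-one A7, which would be heated with (ethynyloxy)triisopropylsilane A8. The same electrocyclic cascade as in alternative 1 would give 4-{[5-acetyl-2,4-bis(benzyloxy)-6-methoxy-3-methylphenyl]methyl}-3-(benzyloxy)-5-[(triisopropylsilyl)oxy]phenol A9.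
- In favour: ring B is complete, including its acetyl, so no acylation of ring B is needed; on this point and on mechanistic precedent the alternative is better than the chosen plan. It is also convergent and base-free.
- Against it here: ring A of A9 has no acetyl and three differently masked oxygens. O-methylation at C1, an acylation that must pick C6 over the very similar C2 (probably through the unmasked C5 oxygen as ortho director), and removal of three benzyl groups would still follow. A7 requires a long synthesis of the hexasubstituted ring B benzylic unit, its methyl ketone must survive the making of the cyclobutenone, and the terminal siloxyalkyne A8 is sensitive.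
- Comparison: the chosen plan is better on ring A regiochemistry, since the atom order of 10 fixes the acetyl at C6. Alternative 3 is better on ring B and on precedent. On step economy the chosen route should be considerably shorter.

Key step: step 6

Assumption: 1, 6 and 10 are taken as commercial.

Remark on the structures: the atom mapping of 9 and 10 onto rings A and B was re-derived and needs no correction. The carbon chain of the enol ether in 12 is cis, which is (E) by the sequence rules.

Remark on the design: the benzyl ether of 9 is kept, and the ring B acetyl is left out of 9 because an aryl methyl ketone would be deprotonated before the lactone. The final acylation is planned as a Houben–Hoesch reaction, which stops after one acylation and spares the methyl ethers.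

## Route

Step 1
Reactants: 1 5-methoxybenzene-1,3-diol (5-methoxyresorcinol)
Product: 2 1-methoxy-3,5-bis(methoxymethoxy)benzene
Conditions: NaH (2.4 equiv), MOMCl (2.4 equiv), DMF, 0 °C to rt
Reagents that add atoms: chloromethyl methyl ether, COCCl
Why: Williamson-type O-alkylation of both phenoxides (MOM protection); the two acetal ethers are installed because they are the directing groups for the next step.

Step 2
Reactants: 2 1-methoxy-3,5-bis(methoxymethoxy)benzene
Product: 4 5-methoxy-1,3-bis(methoxymethoxy)-2-methylbenzene, via [4-methoxy-2,6-bis(methoxymethoxy)phenyl]lithium 3 (not isolated)
Conditions: n-BuLi (1.2 equiv), THF, 0 °C; MeI, −78 °C to rt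
Reagents that add atoms: iodomethane, CI
Why: Directed ortho-metalation: the CH between the two MOM ethers is doubly coordinated and the most acidic, so lithiation should occur there rather than next to the OMe group; the aryllithium 3 is then methylated by SN2 reaction with MeI.

Step 3
Reactants: 4 5-methoxy-1,3-bis(methoxymethoxy)-2-methylbenzene
Product: 5 5-methoxy-2-methylbenzene-1,3-diol
Conditions: HCl (aq., cat.), MeOH, 50 °C, dilute
Reagents that add atoms: none
Why: Acid-catalysed acetal cleavage (MOM removal); methanol as solvent captures the released one-carbon unit as its dimethyl acetal, which limits re-addition to the electron-rich ring.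

Step 4
Reactants: 5 5-methoxy-2-methylbenzene-1,3-diol; 6 prop-2-enoic acid (acrylic acid)
Product: 8 7-hydroxy-5-methoxy-8-methyl-3,4-dihydro-2H-chromen-2-one, via 3-(2,4-dihydroxy-6-methoxy-3-methylphenyl)propanoic acid 7 (not isolated)
Conditions: 6 (1.05 equiv), Amberlyst 15 (sulfonated polystyrene resin, H+ form), toluene, reflux, Dean–Stark
Reagents that add atoms: none
Why: Acid-catalysed Friedel–Crafts conjugate hydroarylation of acrylic acid at one of the two equivalent CH positions of 5 (each ortho to OH and OMe, para to the other OH) gives acid 7, which lactonizes onto the neighbouring hydroxyl as water is removed; this resorcinol–acrylic acid annulation to 3,4-dihydrocoumarins is an established reaction type. The mirror symmetry of 5 makes both sites lead to the same lactone, and one equivalent of 6 limits a second annulation.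

Step 5
Reactants: 8 7-hydroxy-5-methoxy-8-methyl-3,4-dihydro-2H-chromen-2-one
Product: 9 7-(benzyloxy)-5-methoxy-8-methyl-3,4-dihydro-2H-chromen-2-one
Conditions: BnBr (1.1 equiv), K2CO3 (1.5 equiv), dry acetone, reflux
Reagents that add atoms: benzyl bromide, BrCc1ccccc1
Why: Williamson ether synthesis on the only phenol; a weak, anhydrous base is chosen so that the aryl lactone stays closed.

Step 6
Reactants: 9 7-(benzyloxy)-5-methoxy-8-methyl-3,4-dihydro-2H-chromen-2-one; 10 4-methoxy-6-methyl-2H-pyran-2-one
Product: 13 1-[3-{[4-(benzyloxy)-2-hydroxy-6-methoxy-3-methylphenyl]methyl}-2,4-dihydroxy-6-methoxyphenyl]ethanone, via lithium lactone enolate 11 (not isolated), via ring-opened acyl lactone dienolate 12 (not isolated)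
Conditions: LiN(i-Pr)2 (1.05 equiv), THF, −78 °C (9 added to the base); 10 (1.0 equiv), −78 to −40 °C; LiN(SiMe3)2 (2.2 equiv), −40 to 0 °C; aq. HCl
Reagents that add atoms: none
Why: Proposed new method: the lithium enolate 11, generated by adding 9 to LiN(i-Pr)2 at −78 °C so that no free lactone remains for self-condensation, should add to the lactone carbonyl of 10 (new bond C3–C4 of ring A), and collapse of the tetrahedral alkoxide opens the pyrone to the dienolate 12, whose enol ether keeps the carbon chain cis (E by the sequence rules). The carbon that was C5 of the pyrone is the nucleophilic α-position of this dienolate; it lies six atoms from the aryl lactone carbonyl and should attack it in a 6-exo-trig Claisen closure (new bond C5–C6), after which the ring B phenoxide is expelled and two enolizations make ring A aromatic, while an E1cB variant through an acylketene formed from the doubly deprotonated intermediate would lead to the same ring. The closest known reaction types are the carbanion-induced ring transformation of 2-pyranones into benzenes, the base-mediated Claisen cyclization of 3,5,7-triketo esters and of tetraacetic acid lactone to acylphloroglucinols, and the crossed Claisen acylation of ester enolates; new is the 1,2-attack of a lactone enolate on a 4-alkoxy-2-pyranone with the acyl acceptor built into the nucleophile. No stereocentre results, since the sp3 centre at the α-carbon of 12 is racemic and disappears on aromatization. Two selectivities are needed: addition to the pyrone carbonyl instead of deprotonation of its 6-methyl group, which low temperature, the lithium-bound carbonyl and the absence of free amide base during the addition are meant to secure, and Claisen instead of aldol closure, which the substrate secures because the α-carbon bears the benzylic CH2, so that an aldol onto the methyl ketone could only give a reversible spiro adduct that cannot aromatize. LiN(SiMe3)2 is added only after 10 is consumed, to make up for the acidic C–H and O–H groups that appear and would otherwise quench unreacted 11. The aryl ester is a better acyl donor than an alkyl ester and delivers the C2' hydroxyl of ring B without a protecting-group step.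

Step 7
Reactants: 13 1-[3-{[4-(benzyloxy)-2-hydroxy-6-methoxy-3-methylphenyl]methyl}-2,4-dihydroxy-6-methoxyphenyl]ethanone
Product: 14 1-{3-[(2,4-dihydroxy-6-methoxy-3-methylphenyl)methyl]-2,4-dihydroxy-6-methoxyphenyl}ethanone
Conditions: H2 (1 atm), Pd/C (10 wt%), EtOAc/MeOH, rt
Reagents that add atoms: none
Why: Hydrogenolysis of the aryl benzyl ether; the hydrogen-bonded, electron-rich aryl ketone and the diarylmethane carbon are not expected to be reduced at atmospheric pressure and room temperature.

Step 8
Reactants: 14 1-{3-[(2,4-dihydroxy-6-methoxy-3-methylphenyl)methyl]-2,4-dihydroxy-6-methoxyphenyl}ethanone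
Product: 16 1-{3-[(3-acetyl-4,6-dihydroxy-2-methoxy-5-methylphenyl)methyl]-2,4-dihydroxy-6-methoxyphenyl}ethanone (target), via ring B ketiminium chloride 15 (not isolated)
Conditions: MeCN, ZnCl2 (0.3 equiv), HCl (g), Et2O, 0 °C; then H2O, 90 °C
Reagents that add atoms: acetonitrile, CC#N; water, O
Why: Houben–Hoesch acylation: the nitrilium species formed from MeCN, HCl and ZnCl2 attacks the only CH of ring B (ortho to OH and OMe, para to OH), and hydrolysis of the ketiminium salt 15 gives the ketone. Ring A should not compete because all three of its oxygens are conjugated with its acetyl group, and the iminium group of 15 deactivates ring B against a second acylation.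

## Compound list

1 | 5-methoxybenzene-1,3-diol (5-methoxyresorcinol) | COc1cc(O)cc(O)c1 | starting material
2 | 1-methoxy-3,5-bis(methoxymethoxy)benzene | COCOc1cc(OC)cc(OCOC)c1 | intermediate
3 | [4-methoxy-2,6-bis(methoxymethoxy)phenyl]lithium (formed in the flask) | [Li]c1c(OCOC)cc(OC)cc1OCOC | intermediate
4 | 5-methoxy-1,3-bis(methoxymethoxy)-2-methylbenzene | COCOc1cc(OC)cc(OCOC)c1C | intermediate
5 | 5-methoxy-2-methylbenzene-1,3-diol | COc1cc(O)c(C)c(O)c1 | intermediate
6 | prop-2-enoic acid (acrylic acid) | C=CC(=O)O | starting material
7 | 3-(2,4-dihydroxy-6-methoxy-3-methylphenyl)propanoic acid (formed in the flask) | COc1cc(O)c(C)c(O)c1CCC(=O)O | intermediate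
8 | 7-hydroxy-5-methoxy-8-methyl-3,4-dihydro-2H-chromen-2-one | COc1cc(O)c(C)c2OC(=O)CCc12 | intermediate
9 | 7-(benzyloxy)-5-methoxy-8-methyl-3,4-dihydro-2H-chromen-2-one | COc1cc(OCc2ccccc2)c(C)c2OC(=O)CCc12 | intermediate
10 | 4-methoxy-6-methyl-2H-pyran-2-one | COC1=CC(=O)OC(C)=C1 | starting material
11 | lithium 7-(benzyloxy)-5-methoxy-8-methyl-4H-chromen-2-olate, the lithium enolate of 9 (formed in the flask) | [Li]OC1=CCc2c(OC)cc(OCc3ccccc3)c(C)c2O1 | intermediate
12 | lithium dienolate of 7-(benzyloxy)-5-methoxy-3-[(2E)-3-methoxy-5-oxohex-2-enoyl]-8-methyl-3,4-dihydro-2H-chromen-2-one, racemic at C3 of the lactone (formed in the flask) | [Li]O/C(C)=C\C(OC)=C/C(=O)C1Cc2c(OC)cc(OCc3ccccc3)c(C)c2OC1=O | intermediate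
13 | 1-[3-{[4-(benzyloxy)-2-hydroxy-6-methoxy-3-methylphenyl]methyl}-2,4-dihydroxy-6-methoxyphenyl]ethanone | COc1cc(O)c(Cc2c(O)c(C)c(OCc3ccccc3)cc2OC)c(O)c1C(C)=O | intermediate
14 | 1-{3-[(2,4-dihydroxy-6-methoxy-3-methylphenyl)methyl]-2,4-dihydroxy-6-methoxyphenyl}ethanone | COc1cc(O)c(Cc2c(O)c(C)c(O)cc2OC)c(O)c1C(C)=O | intermediate
15 | 1-{3-[(3-acetyl-2,6-dihydroxy-4-methoxyphenyl)methyl]-4,6-dihydroxy-2-methoxy-5-methylphenyl}ethan-1-iminium chloride (formed in the flask) | COc1cc(O)c(Cc2c(O)c(C)c(O)c(C(C)=[NH2+])c2OC)c(O)c1C(C)=O.[Cl-] | intermediate
16 | 1-{3-[(3-acetyl-4,6-dihydroxy-2-methoxy-5-methylphenyl)methyl]-2,4-dihydroxy-6-methoxyphenyl}ethanone | COc1cc(O)c(Cc2c(O)c(C)c(O)c(C(C)=O)c2OC)c(O)c1C(C)=O | target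

## Step count and least certain steps

Total step count: 8. Longest linear sequence: 8 steps (1 to 16); 6 and 10 enter as purchased materials.

**Step 6 (key step, the one step labelled as a proposed new method).**
- What may go wrong: proton transfer from the 6-methyl group of 10 to the basic enolate 11 may outrun 1,2-addition, because the pyrone carbonyl is a deactivated, vinylogous carbonate-like electrophile while its methyl group is fairly acidic. The resulting pyrone anion would then be acylated by the aryl lactone and give the wrong connectivity. Self-condensation of the lactone, or stalling of the opened intermediate as an unreactive doubly deprotonated β-keto lactone, are further possibilities.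
- Fallback (known chemistry), setting out from 5 and returning at 14: commercial 1-(2,4-dihydroxy-6-methoxyphenyl)ethanone F1 is converted by a Mannich reaction (aqueous formaldehyde, dimethylamine, ethanol) into 1-{3-[(dimethylamino)methyl]-2,4-dihydroxy-6-methoxyphenyl}ethanone F2. Aminomethylation is expected at the position between the two hydroxyls, and this regiochemistry would have to be confirmed. Heating F2 with an excess of 5 in dioxane should expel dimethylamine to give an ortho-quinone methide, which 5 captures at either of its equivalent CH positions in a Friedel–Crafts alkylation. This gives 14, and step 8 completes the route.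

**Step 8.**
- What may go wrong: acid-induced scission or scrambling of the methylene bridge (ipso-protonation of the very electron-rich ring B and loss of a stabilized benzylic cation) under HCl and ZnCl2, or slow hydrolysis of the doubly ortho-substituted ketiminium salt.
- Fallback, setting out from 5 and returning at 16: acylation of the dimer is avoided. 5 is acetylated at the monomer stage by the same Houben–Hoesch procedure to 1-(2,4-dihydroxy-6-methoxy-3-methylphenyl)ethanone F3, which has a single free CH. F3 is then heated with the Mannich base F2 in dioxane, so that the quinone methide from F2 alkylates that CH and gives 16 directly. This fallback gives up ring construction in favour of the classical union of two acylphloroglucinol monomers.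

**Step 4.**
- What may go wrong: over-reaction, because 8 is still an electron-rich phenol with one free CH; a second annulation, or C-acylation leading to a chromanone, could compete.
- Fallback, setting out from 5 and returning at 8: hydroarylation of propiolic acid (Pd(OAc)2 as catalyst, CF3CO2H, rt) should give the coumarin 7-hydroxy-5-methoxy-8-methyl-2H-chromen-2-one F4. Its conjugated lactone deactivates the ring enough to stop at one annulation. Hydrogenation of the C3–C4 double bond of F4 (H2, Pd/C, EtOAc) then gives 8.

**Step 5.**
- What may go wrong: opening of the aryl lactone under the basic alkylation conditions, through hydrolysis by carbonate and adventitious water or through transesterification by phenoxide, leading to ring-opened or oligomeric material.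
- Fallback, setting out from 8 and returning at 14: the phenol is silylated under nearly neutral conditions (i-Pr3SiCl, imidazole, DMF) to 5-methoxy-8-methyl-7-[(triisopropylsilyl)oxy]-3,4-dihydro-2H-chromen-2-one F5. F5 is taken through the annulation of step 6 with 10 to give 1-[2,4-dihydroxy-3-({2-hydroxy-6-methoxy-3-methyl-4-[(triisopropylsilyl)oxy]phenyl}methyl)-6-methoxyphenyl]ethanone F6. Desilylation of F6 with Bu4NF in THF gives 14, so this variant also removes the hydrogenation step.

## Further compounds

F1 | step 6 | 1-(2,4-dihydroxy-6-methoxyphenyl)ethanone | COc1cc(O)cc(O)c1C(C)=O
F2 | step 6 | 1-{3-[(dimethylamino)methyl]-2,4-dihydroxy-6-methoxyphenyl}ethanone | COc1cc(O)c(CN(C)C)c(O)c1C(C)=O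
F3 | step 8 | 1-(2,4-dihydroxy-6-methoxy-3-methylphenyl)ethanone | COc1cc(O)c(C)c(O)c1C(C)=O
F4 | step 4 | 7-hydroxy-5-methoxy-8-methyl-2H-chromen-2-one | COc1cc(O)c(C)c2OC(=O)C=Cc12
F5 | step 5 | 5-methoxy-8-methyl-7-[(triisopropylsilyl)oxy]-3,4-dihydro-2H-chromen-2-one | COc1cc(O[Si](C(C)C)(C(C)C)C(C)C)c(C)c2OC(=O)CCc12
F6 | step 5 | 1-[2,4-dihydroxy-3-({2-hydroxy-6-methoxy-3-methyl-4-[(triisopropylsilyl)oxy]phenyl}methyl)-6-methoxyphenyl]ethanone | COc1cc(O)c(Cc2c(O)c(C)c(O[Si](C(C)C)(C(C)C)C(C)C)cc2OC)c(O)c1C(C)=O
A1 | alternative 1 | 3-methoxy-2-{[4-methoxy-2,6-bis(methoxymethoxy)phenyl]methyl}cyclobut-2-en-1-one | COC1=C(Cc2c(OCOC)cc(OC)cc2OCOC)C(=O)C1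
A2 | alternative 1 | triisopropyl(prop-1-yn-1-yloxy)silane | CC#CO[Si](C(C)C)(C(C)C)C(C)C
A3 | alternative 1 | 4-{[4-methoxy-2,6-bis(methoxymethoxy)phenyl]methyl}-5-methoxy-2-methyl-3-[(triisopropylsilyl)oxy]phenol | COc1cc(OCOC)c(Cc2c(O[Si](C(C)C)(C(C)C)C(C)C)c(C)c(O)cc2OC)c(OCOC)c1
A4 | alternative 2 | 4-methoxy-3-{[4-methoxy-2,6-bis(methoxymethoxy)phenyl]methyl}-6-methyl-2H-pyran-2-one | COC1=C(Cc2c(OCOC)cc(OC)cc2OCOC)C(=O)OC(C)=C1
A5 | alternative 2 | methyl propanoate | CCC(=O)OC
A6 | alternative 2 | 1-[2,4-dihydroxy-6-methoxy-3-methyl-5-{[4-methoxy-2,6-bis(methoxymethoxy)phenyl]methyl}phenyl]ethanone | COc1cc(OCOC)c(Cc2c(O)c(C)c(O)c(C(C)=O)c2OC)c(OCOC)c1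
A7 | alternative 3 | 2-{[5-acetyl-2,4-bis(benzyloxy)-6-methoxy-3-methylphenyl]methyl}-3-(benzyloxy)cyclobut-2-en-1-one | O=C1CC(OCc2ccccc2)=C1Cc1c(OCc2ccccc2)c(C)c(OCc2ccccc2)c(C(C)=O)c1OC
A8 | alternative 3 | (ethynyloxy)triisopropylsilane | C#CO[Si](C(C)C)(C(C)C)C(C)C
A9 | alternative 3 | 4-{[5-acetyl-2,4-bis(benzyloxy)-6-methoxy-3-methylphenyl]methyl}-3-(benzyloxy)-5-[(triisopropylsilyl)oxy]phenol | Oc1cc(O[Si](C(C)C)(C(C)C)C(C)C)c(Cc2c(OCc3ccccc3)c(C)c(OCc3ccccc3)c(C(C)=O)c2OC)c(OCc2ccccc2)c1
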